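## Retrosynthetic overview

1. Feature: the O1–C2–C3(OH)–C4(=O)–C4a–C8a array of ring C is the 5-hydroxy-4-pyranone of kojic acid, and its CH2OH carbon sits where C8 and the 8-oxygen are needed, so only C7, C6 and C5 of ring A are missing.
2. Target 19 ⇐ 3-O-benzyl flavone 18 (hydrogenolysis) ⇐ pyranone enoate 15, with ring A closed last through the C4a–C5 bond (intramolecular Claisen acylation, loss of MeOH, aromatization).
3. 15 ⇐ β-keto ester 13 (C7 enol methyl ether) ⇐ acid 9 + potassium methyl malonate 10 (C6 and C5) ⇐ lateral carboxylation of the CH2OMe group of pyranone 7 (C7 from CO2).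
4. 7 ⇐ kojic acid 1 by bromination next to the enolic OH, O-benzylation, Suzuki coupling with boronic acid 4 (C2–C1' bond) and O-methylation of the CH2OH group.
5. Ring order: ring C is bought (kojic acid), ring B is attached in step 3, ring A is formed in step 8.

Key step: step 8

Remark: ring atoms carry flavone numbers throughout (pyranone C3 = C4a, pyranone C2 = C8a, side-chain carbon = C8); 9 and 11 to 15 are racemic at C8, which ends as an aromatic carbon, so no stereocontrol is needed.

## Route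

Step 1
Reactants: 1 kojic acid
Product: 2 2-bromo-3-hydroxy-6-(hydroxymethyl)-4H-pyran-4-one (6-bromokojic acid)
Conditions: NBS (1.05 equiv), DMF, 0 °C to rt
Reagents that add atoms: N-bromosuccinimide, O=C1CCC(=O)N1Br
Why: Electrophilic bromination of the enolic pyranone, directed by the free 5-OH to the adjacent ring carbon (the future flavone C2), the position at which kojic acid also undergoes Mannich and hydroxymethylation reactions.

Step 2
Reactants: 2 2-bromo-3-hydroxy-6-(hydroxymethyl)-4H-pyran-4-one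
Product: 3 3-(benzyloxy)-2-bromo-6-(hydroxymethyl)-4H-pyran-4-one
Conditions: BnBr (1.1 equiv), K2CO3 (1.2 equiv), DMF, rt
Reagents that add atoms: benzyl bromide, BrCc1ccccc1
Why: Williamson etherification; carbonate deprotonates only the acidic enolic OH, so the primary alcohol stays free and the mild base leaves the vinylogous acyl bromide untouched.

Step 3
Reactants: 3 3-(benzyloxy)-2-bromo-6-(hydroxymethyl)-4H-pyran-4-one; 4 (3,4,5-trimethoxyphenyl)boronic acid
Product: 5 3-(benzyloxy)-6-(hydroxymethyl)-2-(3,4,5-trimethoxyphenyl)-4H-pyran-4-one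
Conditions: Pd(PPh3)4 (5 mol %), Na2CO3 (2 equiv), 1,4-dioxane/H2O 4:1, 85 °C
Reagents that add atoms: none
Why: Suzuki–Miyaura coupling; the C–Br bond of the β-bromo enone adds readily to zerovalent palladium, and the free CH2OH and the benzyl ether are tolerated.

Step 4
Reactants: 5 3-(benzyloxy)-6-(hydroxymethyl)-2-(3,4,5-trimethoxyphenyl)-4H-pyran-4-one
Product: 7 3-(benzyloxy)-6-(methoxymethyl)-2-(3,4,5-trimethoxyphenyl)-4H-pyran-4-one, via sodium alkoxide 6 (not isolated)
Conditions: NaH (1.1 equiv), THF, 0 °C; then MeI (1.5 equiv), 0 °C to rt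
Reagents that add atoms: iodomethane, CI
Why: Williamson methylation of the primary alkoxide; with one equivalent of NaH at 0 °C the alcohol is deprotonated well before the lateral CH2, and no electrophilic C–Br remains after step 3.

Step 5
Reactants: 7 3-(benzyloxy)-6-(methoxymethyl)-2-(3,4,5-trimethoxyphenyl)-4H-pyran-4-one
Product: 9 2-[5-(benzyloxy)-4-oxo-6-(3,4,5-trimethoxyphenyl)-4H-pyran-2-yl]-2-methoxyacetic acid (racemic), via lithium dienolate 8 (not isolated)
Conditions: LiN(iPr)2 (1.2 equiv), THF, −78 °C; CO2 (gas), −78 to −20 °C; then cold 1 M HCl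
Reagents that add atoms: carbon dioxide, O=C=O
Why: Lateral (vinylogous) deprotonation of a 2-alkyl-4-pyranone followed by carboxylation of the extended enolate at its exocyclic γ-carbon, as known for 2-methyl-4-pyranones; the new C8 stereocenter is formed racemic and is erased in step 8.

Step 6
Reactants: 9 2-[5-(benzyloxy)-4-oxo-6-(3,4,5-trimethoxyphenyl)-4H-pyran-2-yl]-2-methoxyacetic acid; 10 potassium methyl malonate
Product: 13 methyl 4-[5-(benzyloxy)-4-oxo-6-(3,4,5-trimethoxyphenyl)-4H-pyran-2-yl]-4-methoxy-3-oxobutanoate (racemic), via acyl imidazolide 11 (not isolated), via acylmalonic half ester 12 (not isolated)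
Conditions: CDI (1.2 equiv), THF, rt; then 10 (2 equiv), MgCl2 (2 equiv), Et3N (2 equiv), MeCN, rt to 45 °C; then 1 M HCl
Reagents that add atoms: none
Why: Masamune–Brooks homologation; the acyl imidazolide acylates the magnesium enolate of the malonate half ester under nearly neutral conditions, and the adduct loses CO2 to give the β-keto ester.

Step 7
Reactants: 13 methyl 4-[5-(benzyloxy)-4-oxo-6-(3,4,5-trimethoxyphenyl)-4H-pyran-2-yl]-4-methoxy-3-oxobutanoate
Product: 15 methyl (E)-4-[5-(benzyloxy)-4-oxo-6-(3,4,5-trimethoxyphenyl)-4H-pyran-2-yl]-3,4-dimethoxybut-2-enoate (racemic), via dimethyl ketal 14 (not isolated)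
Conditions: HC(OMe)3 (5 equiv), H2SO4 (cat.), MeOH, rt to 50 °C; then NaHCO3
Reagents that add atoms: trimethyl orthoformate, COC(OC)OC (the methoxy group at C7; it exchanges with the solvent methanol, CO)
Why: Acid-catalysed ketalization and loss of methanol (enol ether formation from a β-keto ester) should give the thermodynamically preferred push–pull (E)-β-methoxy enoate, with OMe trans to CO2Me and the C8 chain cis to the ester; a double-bond isomer toward C8 would give the same delocalized anion in step 8.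

Step 8
Reactants: 15 methyl (E)-4-[5-(benzyloxy)-4-oxo-6-(3,4,5-trimethoxyphenyl)-4H-pyran-2-yl]-3,4-dimethoxybut-2-enoate
Product: 18 3-(benzyloxy)-5-hydroxy-7,8-dimethoxy-2-(3,4,5-trimethoxyphenyl)-4H-chromen-4-one, via lithium trienolate 16 (not isolated), via 4aH-chromene-4,5-dione 17 (not isolated)
Conditions: LiN(SiMe3)2 (2.5 equiv), THF (0.02 M), −78 °C to 60 °C; then 1 M HCl
Reagents that add atoms: none
Why: Proposed new method: LiN(SiMe3)2 removes the C8–H, which is γ to both the pyranone carbonyl and the ester, and the lithium enolate 16 (O–C4=C4a–C8a=C8) attacks the ester carbon C5 with its α-carbon C4a; loss of methoxide gives the 4aH-dione 17, whose acidic C4a–H is then removed so that ring A aromatizes to the phenoxide of 18, which makes the sequence irreversible. The closest known reaction type is the base-mediated Claisen (Dieckmann-type) cyclization of β-polycarbonyl chains masked as pyranones and enol ethers to acylphloroglucinols and 5,7-dihydroxychromones, together with the lateral-enolate acylation of 2-alkyl-4-pyranones; acylation of such an enolate at the ring α-carbon to close a benzo ring has not been shown. Ring A closes in the 6-(enolexo)-exo-trig mode, and the same bond formation can be read as a disrotatory 6π-electrocyclization of the C4a=C8a–C8=C7–C6=C5(O–) trienolate, so it does not depend on a strongly electrophilic ester. No stereocenter is formed, and the racemic C8 center of 15 becomes an aromatic carbon. The step needs C-acylation at C4a only: attack from C8 would give a four-membered ring, O-acylation an eight-membered ring, an aldol closure onto C4 a bridgehead alkene, and C6 cannot be enolized because it is an enol-ether CH. The (E) enol ether holds C5 cis to the C8 chain (the delocalized anion can also correct a wrong geometry), and Li+ can bridge the C4 oxygen and the ester carbonyl, the two oxygens that end as the hydrogen-bonded C4=O/5-OH pair.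

Step 9
Reactants: 18 3-(benzyloxy)-5-hydroxy-7,8-dimethoxy-2-(3,4,5-trimethoxyphenyl)-4H-chromen-4-one
Product: 19 3,5-dihydroxy-7,8-dimethoxy-2-(3,4,5-trimethoxyphenyl)-4H-chromen-4-one (3,5-dihydroxy-7,8,3',4',5'-pentamethoxyflavone)
Conditions: H2 (1 atm), 10% Pd/C, EtOAc/MeOH, rt
Reagents that add atoms: none
Why: Catalytic hydrogenolysis of the benzyl ether; the methyl ethers, the chelated 5-OH and the tetrasubstituted C2=C3 bond of the flavone should survive under balloon pressure at room temperature.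

## Compound list

1 | kojic acid | O=c1cc(CO)occ1O | starting material
2 | 2-bromo-3-hydroxy-6-(hydroxymethyl)-4H-pyran-4-one | O=c1cc(CO)oc(Br)c1O | intermediate
3 | 3-(benzyloxy)-2-bromo-6-(hydroxymethyl)-4H-pyran-4-one | O=c1cc(CO)oc(Br)c1OCc1ccccc1 | intermediate
4 | (3,4,5-trimethoxyphenyl)boronic acid | COc1cc(B(O)O)cc(OC)c1OC | starting material
5 | 3-(benzyloxy)-6-(hydroxymethyl)-2-(3,4,5-trimethoxyphenyl)-4H-pyran-4-one | O=c1cc(CO)oc(-c2cc(OC)c(OC)c(OC)c2)c1OCc1ccccc1 | intermediate
6 | sodium [5-(benzyloxy)-4-oxo-6-(3,4,5-trimethoxyphenyl)-4H-pyran-2-yl]methanolate | [Na+].[O-]Cc1cc(=O)c(OCc2ccccc2)c(-c2cc(OC)c(OC)c(OC)c2)o1 | intermediate (not isolated)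
7 | 3-(benzyloxy)-6-(methoxymethyl)-2-(3,4,5-trimethoxyphenyl)-4H-pyran-4-one | COCc1cc(=O)c(OCc2ccccc2)c(-c2cc(OC)c(OC)c(OC)c2)o1 | intermediate
8 | lithium 3-(benzyloxy)-6-(methoxymethylidene)-2-(3,4,5-trimethoxyphenyl)-6H-pyran-4-olate (lateral dienolate of 7, alkene geometry not fixed) | [Li+].COC=C1C=C([O-])C(OCc2ccccc2)=C(c2cc(OC)c(OC)c(OC)c2)O1 | intermediate (not isolated)
9 | 2-[5-(benzyloxy)-4-oxo-6-(3,4,5-trimethoxyphenyl)-4H-pyran-2-yl]-2-methoxyacetic acid (racemic) | COC(C(=O)O)c1cc(=O)c(OCc2ccccc2)c(-c2cc(OC)c(OC)c(OC)c2)o1 | intermediate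
10 | potassium methyl malonate | COC(=O)CC(=O)[O-].[K+] | starting material
11 | 2-[5-(benzyloxy)-4-oxo-6-(3,4,5-trimethoxyphenyl)-4H-pyran-2-yl]-1-(1H-imidazol-1-yl)-2-methoxyethan-1-one (racemic) | COC(C(=O)n1ccnc1)c1cc(=O)c(OCc2ccccc2)c(-c2cc(OC)c(OC)c(OC)c2)o1 | intermediate (not isolated)
12 | 2-{2-[5-(benzyloxy)-4-oxo-6-(3,4,5-trimethoxyphenyl)-4H-pyran-2-yl]-2-methoxyacetyl}-3-methoxy-3-oxopropanoic acid (formed as its magnesium chelate, mixture of stereoisomers) | COC(=O)C(C(=O)O)C(=O)C(OC)c1cc(=O)c(OCc2ccccc2)c(-c2cc(OC)c(OC)c(OC)c2)o1 | intermediate (not isolated)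
13 | methyl 4-[5-(benzyloxy)-4-oxo-6-(3,4,5-trimethoxyphenyl)-4H-pyran-2-yl]-4-methoxy-3-oxobutanoate (racemic) | COC(=O)CC(=O)C(OC)c1cc(=O)c(OCc2ccccc2)c(-c2cc(OC)c(OC)c(OC)c2)o1 | intermediate
14 | methyl 4-[5-(benzyloxy)-4-oxo-6-(3,4,5-trimethoxyphenyl)-4H-pyran-2-yl]-3,3,4-trimethoxybutanoate (racemic) | COC(=O)CC(OC)(OC)C(OC)c1cc(=O)c(OCc2ccccc2)c(-c2cc(OC)c(OC)c(OC)c2)o1 | intermediate (not isolated)
15 | methyl (E)-4-[5-(benzyloxy)-4-oxo-6-(3,4,5-trimethoxyphenyl)-4H-pyran-2-yl]-3,4-dimethoxybut-2-enoate (racemic) | COC(=O)/C=C(/OC)C(OC)c1cc(=O)c(OCc2ccccc2)c(-c2cc(OC)c(OC)c(OC)c2)o1 | intermediate (key-step precursor)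
16 | lithium trienolate of 15 (C8-deprotonated, delocalized over C4–O and the ester; alkene geometry labile) | [Li+].COC(=O)C=C(OC)C(OC)=C1C=C([O-])C(OCc2ccccc2)=C(c2cc(OC)c(OC)c(OC)c2)O1 | intermediate (not isolated)
17 | 3-(benzyloxy)-7,8-dimethoxy-2-(3,4,5-trimethoxyphenyl)-4aH-chromene-4,5-dione (racemic) | COC1=CC(=O)C2C(=O)C(OCc3ccccc3)=C(c3cc(OC)c(OC)c(OC)c3)OC2=C1OC | intermediate (not isolated)
18 | 3-(benzyloxy)-5-hydroxy-7,8-dimethoxy-2-(3,4,5-trimethoxyphenyl)-4H-chromen-4-one | COc1cc(-c2oc3c(OC)c(OC)cc(O)c3c(=O)c2OCc2ccccc2)cc(OC)c1OC | intermediate (key-step product)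
19 | 3,5-dihydroxy-7,8-dimethoxy-2-(3,4,5-trimethoxyphenyl)-4H-chromen-4-one | COc1cc(-c2oc3c(OC)c(OC)cc(O)c3c(=O)c2O)cc(OC)c1OC | target

## Step count and risks

Total step count: 9. Longest linear sequence: 9 steps, from kojic acid 1.

**Step 8 (ring A closure).** The doubly stabilized anion may be too unreactive to close, may react between molecules (Claisen or Michael oligomerization), or the pyranone may be opened by the methoxide set free. The fallback closes the same C4a–C5 bond thermally by the known acetic anhydride/sodium acetate benzannulation of 4-aryl- and 4-heteroarylbutenoic acids (Stobbe-type ring closure through a dienylketene). It sets out from 15 and comes back at 18. The methyl ester of 15 would be cleaved with Me3SnOH (1,2-dichloroethane, 80 °C) to (E)-4-[5-(benzyloxy)-4-oxo-6-(3,4,5-trimethoxyphenyl)-4H-pyran-2-yl]-3,4-dimethoxybut-2-enoic acid F1. Heating F1 in Ac2O with NaOAc should give the mixed acetic anhydride F2. Loss of acetic acid across C8–H and the acyl group should give the dienylketene 4-[5-(benzyloxy)-4-oxo-6-(3,4,5-trimethoxyphenyl)-4H-pyran-2-yl]-3,4-dimethoxybuta-1,3-dien-1-one F3. A 6π-electrocyclization of F3 onto the C4a=C8a bond gives dione 17, which tautomerizes and is acetylated in the same flask to 5-acetoxy-3-(benzyloxy)-7,8-dimethoxy-2-(3,4,5-trimethoxyphenyl)-4H-chromen-4-one F4. Methanolysis of the aryl acetate (K2CO3, MeOH, rt) then returns 18.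

**Step 5 (lateral carboxylation).** The extended enolate may be carboxylated at the ring carbon instead of the lateral carbon, the amide base may attack the pyranone, or the vinylogous β-keto acid may lose CO2 during acidification and isolation. The fallback avoids the lateral anion and the acid and builds the chain from the aldehyde oxidation level. It sets out from alcohol 5 and comes back at 15, which makes steps 4 to 7 unnecessary. MnO2 (CH2Cl2, rt) should oxidize the activated primary alcohol to 5-(benzyloxy)-4-oxo-6-(3,4,5-trimethoxyphenyl)-4H-pyran-2-carbaldehyde F5. Lithium methyl propiolate F6, made from methyl propiolate and LiN(SiMe3)2 in THF at −78 °C, would add to F5 to give methyl 4-[5-(benzyloxy)-4-oxo-6-(3,4,5-trimethoxyphenyl)-4H-pyran-2-yl]-4-hydroxybut-2-ynoate F7. Methylation with MeI and Ag2O (CH2Cl2, rt) should give methyl 4-[5-(benzyloxy)-4-oxo-6-(3,4,5-trimethoxyphenyl)-4H-pyran-2-yl]-4-methoxybut-2-ynoate F8. Base-catalysed conjugate addition of methanol (NaOMe cat., MeOH, 0 °C to rt) to the ynoate should then give the (E)-β-methoxy enoate 15.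

**Step 7 (enol ether formation).** The ketal may lose methanol toward C8 instead of C6, the Z enol ether may form, or the conversion may stall at the ketal under the acidic conditions. The fallback forms the C7–OMe bond by addition–elimination of methoxide at C7 instead of O-methylation. It sets out from 13 and comes back at 15. Enol tosylation (TsCl, N-methylimidazole, Et3N, CH2Cl2, 0 °C) should give methyl 4-[5-(benzyloxy)-4-oxo-6-(3,4,5-trimethoxyphenyl)-4H-pyran-2-yl]-4-methoxy-3-(tosyloxy)but-2-enoate F9. Treatment of F9 with NaOMe in MeOH at 0 °C should replace the tosylate by methoxide and give 15.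

## Further compounds

F1 | step 8 | (E)-4-[5-(benzyloxy)-4-oxo-6-(3,4,5-trimethoxyphenyl)-4H-pyran-2-yl]-3,4-dimethoxybut-2-enoic acid (racemic) | O=C(O)/C=C(/OC)C(OC)c1cc(=O)c(OCc2ccccc2)c(-c2cc(OC)c(OC)c(OC)c2)o1
F2 | step 8 | acetic (E)-4-[5-(benzyloxy)-4-oxo-6-(3,4,5-trimethoxyphenyl)-4H-pyran-2-yl]-3,4-dimethoxybut-2-enoic anhydride (racemic) | CC(=O)OC(=O)/C=C(/OC)C(OC)c1cc(=O)c(OCc2ccccc2)c(-c2cc(OC)c(OC)c(OC)c2)o1
F3 | step 8 | 4-[5-(benzyloxy)-4-oxo-6-(3,4,5-trimethoxyphenyl)-4H-pyran-2-yl]-3,4-dimethoxybuta-1,3-dien-1-one (dienylketene) | O=C=CC(OC)=C(OC)c1cc(=O)c(OCc2ccccc2)c(-c2cc(OC)c(OC)c(OC)c2)o1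
F4 | step 8 | 5-acetoxy-3-(benzyloxy)-7,8-dimethoxy-2-(3,4,5-trimethoxyphenyl)-4H-chromen-4-one | COc1cc(-c2oc3c(OC)c(OC)cc(OC(C)=O)c3c(=O)c2OCc2ccccc2)cc(OC)c1OC
F5 | step 5 | 5-(benzyloxy)-4-oxo-6-(3,4,5-trimethoxyphenyl)-4H-pyran-2-carbaldehyde | O=Cc1cc(=O)c(OCc2ccccc2)c(-c2cc(OC)c(OC)c(OC)c2)o1
F6 | step 5 | lithium methyl propiolate (lithium 3-methoxy-3-oxoprop-1-yn-1-ide) | [Li+].[C-]#CC(=O)OC
F7 | step 5 | methyl 4-[5-(benzyloxy)-4-oxo-6-(3,4,5-trimethoxyphenyl)-4H-pyran-2-yl]-4-hydroxybut-2-ynoate (racemic) | COC(=O)C#CC(O)c1cc(=O)c(OCc2ccccc2)c(-c2cc(OC)c(OC)c(OC)c2)o1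
F8 | step 5 | methyl 4-[5-(benzyloxy)-4-oxo-6-(3,4,5-trimethoxyphenyl)-4H-pyran-2-yl]-4-methoxybut-2-ynoate (racemic) | COC(=O)C#CC(OC)c1cc(=O)c(OCc2ccccc2)c(-c2cc(OC)c(OC)c(OC)c2)o1
F9 | step 7 | methyl 4-[5-(benzyloxy)-4-oxo-6-(3,4,5-trimethoxyphenyl)-4H-pyran-2-yl]-4-methoxy-3-(tosyloxy)but-2-enoate (racemic, alkene geometry not fixed) | COC(=O)C=C(OS(=O)(=O)c1ccc(C)cc1)C(OC)c1cc(=O)c(OCc2ccccc2)c(-c2cc(OC)c(OC)c(OC)c2)o1
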